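## Analysis of the target

Target 22 is methyl 2,4-dihydroxy-3,5-bis(3-methylbut-2-enyl)-6-(2-phenylethyl)benzoate: a single benzene ring (ring A) with all six positions substituted, and an unfunctionalised phenyl ring on a two-carbon tether. Ring A is numbered as in the benzoate throughout: C1 CO2Me, C2 OH, C3 prenyl, C4 OH, C5 prenyl, C6 phenethyl. There is no stereocenter and no configured double bond, because both side-chain alkenes end in gem-dimethyl groups, so the problem is purely one of regiochemistry. The sensitive groups are the two prenyl groups ortho to phenols, which close to 2,2-dimethylchromans under acid and add halogen electrophiles, and the oxidisable resorcinol. The 2,4-dioxygenated benzoic acid also decarboxylates easily as long as it is not esterified. The difficulty is that six different neighbours must be placed in a fixed order, and electrophilic prenylation of a resorcylate cannot tell C3 from C5 and competes with O-alkylation. The strategy rests on the oxygens at C2 and C4 being meta with the prenyl-bearing C3 between them: C2 can be a ketene carbonyl carbon and C3–C4 the two carbons of a prenyl-substituted ynol ether. C5, C6 and C1 then come from the vinylketene, whose unsubstituted terminus C1 remains as the only ring C–H for late introduction of the ester carbon.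

## Retrosynthetic reasoning

**C4–O silyl ether (22 back to 21).** The two phenols stay differentiated until the end, C4–O as a triisopropylsilyl ether. The last step is then a buffered fluoride cleavage, not an acidic deprotection that would endanger the ortho-prenyl phenols.

**C1–carboxyl bond (21 back to 20, 19 and 18).** The bond between C1 and the ester carbon is cut. In phenol 18, C1 is the only ring C–H and is ortho to the free C2 hydroxyl, so a chelation-directed ortho-formylation has no regiochemical choice. Oxidation of aldehyde 19 to acid 20 and O-methylation to 21 complete the ester. Carrying the ester through ring formation would require a more elaborate, electron-poor alkenyl terminus in the diazo enone and would put synthetic risk into the precursor. The price is three functional-group steps after the annulation.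

**Ring A (18 back to 8 and 13).** The ring bonds C2–C3, C4–C5 and C1–C2 are cut, which splits 18 into diazo enone 8 and siloxyalkyne 13. In the forward direction a fourth ring bond, C5–C6, is also new, because the alkenyl carbon C6 migrates from the carbonyl carbon (C2) to the diazo carbon (C5) when the ketene is formed. The cut is made here because it leaves each prenyl group attached to one building block (the C3 prenyl on 13, the C5 prenyl on the diazo carbon of 8). Their positions are therefore fixed by connectivity and not by the selectivity of an aromatic substitution. The forward reaction has to generate vinylketene 14, join it to 13 with the correct orientation, and aromatise through 15, 16 and 17.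

**Diazo group (8 back to 7 and 6).** The C=N2 unit is traced to the CH2 group at C4 of enone 6. That carbon must first be activated as the trifluoroacetyl diketone 7, because a simple ketone enolate does not accept a diazo group cleanly. Enone 6 can enolise only on this side, so the position of the diazo group is not in question.

**Enone chain (6 back to 5, then 2 and 3).** The bond between the carbonyl carbon and the future diazo carbon is cut. This gives enal 2 and the Grignard reagent 4 made from bromide 3, which delivers the diazo carbon and its prenyl group in one piece. An aldehyde is chosen over an acyl derivative because 1,2-addition is clean; the carbinol 5 is then oxidised.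

**Exocyclic methylene (2 back to 1).** The CH2= carbon, the future C1 of ring A, is removed from 2, leaving the unbranched aldehyde 1. The forward step is an α-methylenation, which cannot over-react because the product has no α-hydrogen.

**Siloxyalkyne (13 back to 12, 10 and 9).** The O–Si bond and then the alkyne C–C bond are cut: ynolate 12 arises from ester 10 by one-carbon homologation. The ester carbonyl carbon becomes the oxygen-bearing alkyne carbon (future C4) and the inserted carbon becomes future C3, carrying the prenyl group of acid 9.

## Alternatives that were turned down

**Alternative 1: aryne difunctionalisation across C6 and C1.**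
- Disconnection: the C6–CH2 bond of the phenethyl group and the C1–carboxyl bond are cut, leading back to the pentasubstituted aryl chloride A2 with ring A already in place.
- Forward key step: a hindered lithium amide removes the single ring hydrogen of A2 (between chlorine and an alkoxy group) and chloride loss gives the C1–C6 aryne. A phenethyl Grignard reagent adds at C6, the carbon remote from the C2 alkoxy group, and the aryl-magnesium at C1 is acylated by a chloroformate to give A1.
- For: the arene is bought and not built, two substituents including the ester enter in one flask, and the regiochemistry of addition is set by the inductive effect of the C2 oxygen. On step count and convergence it is stronger than the chosen route.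
- Against:
  - A2 carries two CH2 groups that are both benzylic and allylic, whose acidity invites competing deprotonation by the amide base.
  - The aryne is formed next to the C5 prenyl group, a tethered trisubstituted alkene that can trap it intramolecularly (ene or (2+2)) before the bimolecular Grignard addition.
  - The nucleophile must attack an aryne carbon flanked by that prenyl group, and the resulting doubly flanked aryl-magnesium must still be acylated.
  - A1 needs acidic removal of two methoxymethyl ethers ortho to prenyl groups, which are the conditions that close chromans.
- Comparison: the chosen route is longer, but no strong base or acid ever meets the prenylated arene and its last step is a buffered fluoride cleavage.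

**Alternative 2: biomimetic aldol aromatisation of a diketo-dioxinone.**
- Disconnection: only the C1–C6 bond of ring A is cut, giving the open-chain diketo-dioxinone A4.
- Forward key step: with a tertiary amine base the dioxinone α-carbon (C1) adds to the terminal ketone (C6), and dehydration and enolisation give benzodioxinone A3. Alkoxide opening of the dioxinone would then give the methyl ester and free the C2 hydroxyl.
- For: all ring carbons, both oxygens and the ester carbon come with the chain; no phenol protection and no oxidation-state changes are needed. After ring formation it needs one step where the chosen route needs four, so on that point it is clearly stronger.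
- Against:
  - A4 needs prenyl groups on both carbons that lie between carbonyl groups (future C3 and C5). Placing two C-prenyl groups selectively on a polycarbonyl chain has to overcome O-allylation, double alkylation and attack at the wrong end of the allyl unit, twice and at two different sites.
  - The closing aldol must engage a ketone next to a branched carbon.
  - Closure through an enol oxygen to a pyranone is an open competing path.
  - The uncertainty therefore sits in making the precursor and not in the key step.
- Comparison: in the chosen route both prenyl groups are fixed by the building blocks 3 and 9, and the precursors 8 and 13 are reached by standard reactions.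

**Alternative 3: pyrone Diels–Alder with a ketene acetal.**
- Disconnection: the C3–C4 and C5–C6 bonds are cut, giving the fully substituted pyrone A6 (ring atoms C3, C2, C1, C6) and the ketene bis(silyl) acetal A7 (C4 and C5).
- Forward key step: the prenyl-bearing nucleophilic carbon of A7 bonds to the electrophilic pyrone carbon that becomes C6, and the acetal carbon bonds to the one that becomes C3. The bridged lactone loses carbon dioxide, elimination of silanol aromatises the ring, and aqueous work-up gives A5, which needs only acetate removal.
- For: the ester is already at C1, the two oxygens are differentiated, and the partners are strongly and correctly polarised. It is stronger than the chosen route in the steps after ring formation.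
- Against:
  - A6 needs its own multi-step synthesis, including C-prenylation of a 4-hydroxypyrone where O-alkylation competes.
  - The cycloaddition must form both new bonds at carbons that become fully substituted in the bicyclic adduct, between a pyrone substituted at both diene termini and a trisubstituted ketene acetal.
  - The acetoxy donor lowers the electron demand of the diene.
  - The ketene acetal can instead attack the acetate or stop at conjugate addition.
- Comparison: the chosen cascade closes ring A intramolecularly at an unsubstituted CH2 terminus by electrocyclisation, which tolerates crowding better.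

Key step: step 8

## Route

Remark on the chemistry: compounds 1, 3 and 9 are taken as purchased; ring positions C1–C6 are those of benzoate 22.

Step 1
Reactants: 1 4-phenylbutanal
Product: 2 2-methylidene-4-phenylbutanal
Conditions: CH2O (37% aq), pyrrolidine (10 mol %), EtCO2H (10 mol %), i-PrOH, 45 °C
Reagents that add atoms: formaldehyde, C=O
Why: Amine-catalysed Mannich condensation with formaldehyde followed by elimination of the amine (organocatalytic α-methylenation) is general for unbranched aldehydes; the product has no α-hydrogen left and cannot react a second time.

Step 2
Reactants: 2 2-methylidene-4-phenylbutanal; 3 5-bromo-2-methylpent-2-ene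
Product: 5 7-methyl-2-(2-phenylethyl)octa-1,6-dien-3-ol (racemic), via (4-methylpent-3-enyl)magnesium bromide 4 (not isolated)
Conditions: 3, Mg, THF, rt; then 2, −78 → 0 °C; NH4Cl (aq)
Reagents that add atoms: none
Why: Grignard 1,2-addition: without copper the alkylmagnesium halide attacks the aldehyde carbonyl of the enal and not its conjugate position. The carbinol stereocenter is formed racemic and is removed by the oxidation in step 3.

Step 3
Reactants: 5 7-methyl-2-(2-phenylethyl)octa-1,6-dien-3-ol
Product: 6 7-methyl-2-(2-phenylethyl)octa-1,6-dien-3-one
Conditions: Dess–Martin periodinane, CH2Cl2, 0 °C → rt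
Reagents that add atoms: none
Why: Dess–Martin oxidation of the secondary allylic alcohol under near-neutral conditions should give the enone without touching the trisubstituted alkene or moving the 1,1-disubstituted double bond; the α-methylene ketone is used promptly because such enones dimerise on standing.

Step 4
Reactants: 6 7-methyl-2-(2-phenylethyl)octa-1,6-dien-3-one
Product: 7 1,1,1-trifluoro-3-(3-methylbut-2-enyl)-5-methylidene-7-phenylheptane-2,4-dione (keto–enol mixture)
Conditions: LiN(SiMe3)2, THF, −78 °C (ketone added to base); CF3CO2CH2CF3, −78 °C; HCl (aq)
Reagents that add atoms: 2,2,2-trifluoroethyl trifluoroacetate, O=C(OCC(F)(F)F)C(F)(F)F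
Why: Kinetic deprotonation can occur only at C4, since the other neighbour of the carbonyl is an alkene carbon, and the lithium enolate undergoes Claisen-type C-acylation by the activated trifluoroacetate (activation stage of the detrifluoroacetylative diazo transfer, which suits enones). Low temperature and inverse addition keep the enolate from adding to unreacted enone.

Step 5
Reactants: 7 1,1,1-trifluoro-3-(3-methylbut-2-enyl)-5-methylidene-7-phenylheptane-2,4-dione
Product: 8 4-diazo-7-methyl-2-(2-phenylethyl)octa-1,6-dien-3-one
Conditions: MeSO2N3, Et3N, H2O (1 equiv), MeCN, rt
Reagents that add atoms: methanesulfonyl azide, CS(=O)(=O)N=[N+]=[N-]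
Why: Regitz-type deacylative diazo transfer: the diketone enolate attacks the terminal nitrogen of the sulfonyl azide and the adduct fragments with loss of the trifluoroacetyl group as the N-sulfonyl amide, leaving the diazo group on the prenyl-bearing carbon. The mild amine base leaves the enone untouched.

Step 6
Reactants: 9 4-methylpent-3-enoic acid
Product: 10 ethyl 4-methylpent-3-enoate
Conditions: EtI, K2CO3, DMF, rt
Reagents that add atoms: iodoethane, CCI
Why: Carboxylate O-alkylation under weakly basic conditions; acid-catalysed esterification is avoided because this β,γ-unsaturated acid lactonises through its tertiary cation, and the mild base should not move the double bond into conjugation.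

Step 7
Reactants: 10 ethyl 4-methylpent-3-enoate
Product: 13 triisopropyl[(5-methylhex-4-en-1-ynyl)oxy]silane, via lithium dibromo enolate 11 (not isolated), via lithium ynolate 12 (not isolated)
Conditions: CH2Br2, lithium 2,2,6,6-tetramethylpiperidide, THF, −78 °C; 10; LiN(SiMe3)2; n-BuLi, −78 °C → rt; i-Pr3SiCl, −78 °C → rt
Reagents that add atoms: dibromomethane, BrCBr; chlorotriisopropylsilane, CC(C)[Si](Cl)(C(C)C)C(C)C
Why: Kowalski ester homologation stopped at the ynolate: dibromomethyllithium adds to the ester, the derived enolate 11 undergoes bromine–lithium exchange, and the carbenoid rearranges with 1,2-shift of the prenyl group to ynolate 12. The bulky silyl chloride then silylates oxygen and not carbon. Carbonyl addition of the weakly basic carbenoid at −78 °C is expected to outrun enolisation of the ester.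

Step 8
Reactants: 8 4-diazo-7-methyl-2-(2-phenylethyl)octa-1,6-dien-3-one; 13 triisopropyl[(5-methylhex-4-en-1-ynyl)oxy]silane
Product: 18 2,4-bis(3-methylbut-2-enyl)-5-(2-phenylethyl)-3-(triisopropylsilyloxy)phenol, via vinylketene 14 (not isolated), via 4-alkenylcyclobutenone 15 (not isolated), via dienylketene 16 (not isolated), via cyclohexa-2,4-dienone 17 (not isolated)
Conditions: 8 (1.2 equiv), 13 (1.0 equiv), ClCH2CH2Cl, hν (254 nm, low-pressure Hg lamps, quartz), rt; then 80 °C
Reagents that add atoms: none
Why: Irradiation of 8 expels nitrogen with concerted 1,2-shift of the alkenyl group from the carbonyl carbon to the diazo carbon (photochemical Wolff rearrangement; this shift makes C5–C6) and gives vinylketene 14, whose carbonyl carbon is the future C2. The electron-rich alkyne 13 adds across the ketene C=C in a (2+2) cycloaddition that forms C2–C3 and C4–C5 and gives 15, and four-electron conrotatory opening of 15, by light or at 80 °C, breaks C2–C5 and gives dienylketene 16. Ring A is closed by thermal six-electron disrotatory electrocyclisation of 16 between the ketene carbon C2 and the unsubstituted methylene terminus C1, and dienone 17 tautomerises irreversibly to phenol 18. The closest known reaction type is the Danheiser benzannulation in its diazo ketone form with siloxyalkynes, used here at the pentasubstituted end of its range. No stereocenter is formed: the quaternary carbon of 15 and the double-bond geometry of 16 vanish on aromatisation, and because the opening of 15 is reversible, material that opens with the alkenyl group turned outward returns to 15 until it leaves through the productive (3E) isomer. The selectivity needed is regiochemical in the (2+2) step and is secured by the polarisation of 13: its oxygen makes the prenyl-bearing carbon nucleophilic, so this carbon bonds to the electrophilic ketene carbon C2 and the silyloxy group ends at C4, meta to the new hydroxyl. Chemoselectivity rests on the ynol ether being far more reactive toward the ketene than the trisubstituted prenyl double bonds, and on the Wolff shift outrunning 1,2-hydrogen migration from the CH2 next to the diazo carbon, which the concerted photochemical pathway from the s-Z conformer favours.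

Step 9
Reactants: 18 2,4-bis(3-methylbut-2-enyl)-5-(2-phenylethyl)-3-(triisopropylsilyloxy)phenol
Product: 19 2-hydroxy-3,5-bis(3-methylbut-2-enyl)-6-(2-phenylethyl)-4-(triisopropylsilyloxy)benzaldehyde
Conditions: MgCl2, Et3N, (CH2O)n, MeCN, reflux; HCl (aq, dilute, cold)
Reagents that add atoms: paraformaldehyde (reacts as formaldehyde), C=O
Why: Casnati–Skattebøl ortho-formylation: the magnesium phenoxide delivers formaldehyde to the ortho carbon through a chelate, and the benzylic alkoxide is oxidised by hydride transfer to a second formaldehyde. C1 is the only ring C–H, ortho to the free hydroxyl and para to the silyloxy group, so there is no regiochemical choice, and the non-acidic medium spares the prenyl groups and the silyl ether.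

Step 10
Reactants: 19 2-hydroxy-3,5-bis(3-methylbut-2-enyl)-6-(2-phenylethyl)-4-(triisopropylsilyloxy)benzaldehyde
Product: 20 2-hydroxy-3,5-bis(3-methylbut-2-enyl)-6-(2-phenylethyl)-4-(triisopropylsilyloxy)benzoic acid
Conditions: NaClO2, NaH2PO4, 2-methylbut-2-ene (large excess), t-BuOH/THF/H2O, 0 °C → rt
Reagents that add atoms: sodium chlorite, [Na+].[O-]Cl=O
Why: Pinnick oxidation: chlorous acid adds to the aldehyde and fragments to the acid and hypochlorous acid, which the large excess of 2-methylbut-2-ene should intercept before it adds to the prenyl double bonds; the ring has no free position for chlorination. The acid is carried on without storage because 2-hydroxy-4-oxygenated benzoic acids decarboxylate easily.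

Step 11
Reactants: 20 2-hydroxy-3,5-bis(3-methylbut-2-enyl)-6-(2-phenylethyl)-4-(triisopropylsilyloxy)benzoic acid
Product: 21 methyl 2-hydroxy-3,5-bis(3-methylbut-2-enyl)-6-(2-phenylethyl)-4-(triisopropylsilyloxy)benzoate
Conditions: Me3SiCHN2, PhMe/MeOH, 0 °C
Reagents that add atoms: (trimethylsilyl)diazomethane, C[Si](C)(C)C=[N+]=[N-]
Why: Esterification with (trimethylsilyl)diazomethane in methanol is fast for carboxylic acids and slow for phenols; the C2 hydroxyl is in addition hydrogen-bonded to the carboxyl and flanked on both sides, so only the methyl ester should form.

Step 12
Reactants: 21 methyl 2-hydroxy-3,5-bis(3-methylbut-2-enyl)-6-(2-phenylethyl)-4-(triisopropylsilyloxy)benzoate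
Product: 22 methyl 2,4-dihydroxy-3,5-bis(3-methylbut-2-enyl)-6-(2-phenylethyl)benzoate
Conditions: Bu4NF, AcOH, THF, 0 °C
Reagents that add atoms: none
Why: Fluoride cleaves the aryl silyl ether through pentacoordinate silicon with the phenoxide as leaving group. Buffering with acetic acid keeps the medium near neutral, so the ester is untouched and the ortho-prenyl phenols meet neither strong base nor the acid that would close chromans.

## Compound list

1 | 4-phenylbutanal | O=CCCCc1ccccc1 | starting material
2 | 2-methylidene-4-phenylbutanal | C=C(CCc1ccccc1)C=O | intermediate
3 | 5-bromo-2-methylpent-2-ene | CC(C)=CCCBr | starting material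
4 | (4-methylpent-3-enyl)magnesium bromide | CC(C)=CCC[Mg]Br | intermediate (not isolated)
5 | 7-methyl-2-(2-phenylethyl)octa-1,6-dien-3-ol (racemic) | C=C(CCc1ccccc1)C(O)CCC=C(C)C | intermediate
6 | 7-methyl-2-(2-phenylethyl)octa-1,6-dien-3-one | C=C(CCc1ccccc1)C(=O)CCC=C(C)C | intermediate
7 | 1,1,1-trifluoro-3-(3-methylbut-2-enyl)-5-methylidene-7-phenylheptane-2,4-dione (keto–enol mixture) | C=C(CCc1ccccc1)C(=O)C(CC=C(C)C)C(=O)C(F)(F)F | intermediate
8 | 4-diazo-7-methyl-2-(2-phenylethyl)octa-1,6-dien-3-one | C=C(CCc1ccccc1)C(=O)C(=[N+]=[N-])CC=C(C)C | intermediate
9 | 4-methylpent-3-enoic acid | CC(C)=CCC(=O)O | starting material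
10 | ethyl 4-methylpent-3-enoate | CCOC(=O)CC=C(C)C | intermediate
11 | lithium 1,1-dibromo-5-methylhexa-1,4-dien-2-olate | [Li]OC(CC=C(C)C)=C(Br)Br | intermediate (not isolated)
12 | lithium 5-methylhex-4-en-1-yn-1-olate | [Li]OC#CCC=C(C)C | intermediate (not isolated)
13 | triisopropyl[(5-methylhex-4-en-1-ynyl)oxy]silane | CC(C)=CCC#CO[Si](C(C)C)(C(C)C)C(C)C | intermediate
14 | 2-(3-methylbut-2-enyl)-3-(2-phenylethyl)buta-1,3-dien-1-one | O=C=C(CC=C(C)C)C(=C)CCc1ccccc1 | intermediate (not isolated)
15 | 2,4-bis(3-methylbut-2-enyl)-4-(4-phenylbut-1-en-2-yl)-3-(triisopropylsilyloxy)cyclobut-2-en-1-one (racemic) | O=C1C(CC=C(C)C)=C(O[Si](C(C)C)(C(C)C)C(C)C)C1(CC=C(C)C)C(=C)CCc1ccccc1 | intermediate (not isolated)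
16 | (3E)-2,4-bis(3-methylbut-2-enyl)-5-(2-phenylethyl)-3-(triisopropylsilyloxy)hexa-1,3,5-trien-1-one | O=C=C(CC=C(C)C)/C(O[Si](C(C)C)(C(C)C)C(C)C)=C(/CC=C(C)C)C(=C)CCc1ccccc1 | intermediate (not isolated)
17 | 2,4-bis(3-methylbut-2-enyl)-5-(2-phenylethyl)-3-(triisopropylsilyloxy)cyclohexa-2,4-dien-1-one | O=C1CC(CCc2ccccc2)=C(CC=C(C)C)C(O[Si](C(C)C)(C(C)C)C(C)C)=C1CC=C(C)C | intermediate (not isolated)
18 | 2,4-bis(3-methylbut-2-enyl)-5-(2-phenylethyl)-3-(triisopropylsilyloxy)phenol | CC(C)=CCc1c(O)cc(CCc2ccccc2)c(CC=C(C)C)c1O[Si](C(C)C)(C(C)C)C(C)C | intermediate
19 | 2-hydroxy-3,5-bis(3-methylbut-2-enyl)-6-(2-phenylethyl)-4-(triisopropylsilyloxy)benzaldehyde | O=Cc1c(O)c(CC=C(C)C)c(O[Si](C(C)C)(C(C)C)C(C)C)c(CC=C(C)C)c1CCc1ccccc1 | intermediate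
20 | 2-hydroxy-3,5-bis(3-methylbut-2-enyl)-6-(2-phenylethyl)-4-(triisopropylsilyloxy)benzoic acid | O=C(O)c1c(O)c(CC=C(C)C)c(O[Si](C(C)C)(C(C)C)C(C)C)c(CC=C(C)C)c1CCc1ccccc1 | intermediate
21 | methyl 2-hydroxy-3,5-bis(3-methylbut-2-enyl)-6-(2-phenylethyl)-4-(triisopropylsilyloxy)benzoate | COC(=O)c1c(O)c(CC=C(C)C)c(O[Si](C(C)C)(C(C)C)C(C)C)c(CC=C(C)C)c1CCc1ccccc1 | intermediate
22 | methyl 2,4-dihydroxy-3,5-bis(3-methylbut-2-enyl)-6-(2-phenylethyl)benzoate | COC(=O)c1c(O)c(CC=C(C)C)c(O)c(CC=C(C)C)c1CCc1ccccc1 | target

## Step count and least certain steps

Total step count: 12. Longest linear sequence: 10 steps (steps 1–5, then 8–12); the siloxyalkyne branch (steps 6 and 7) joins at step 8.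

**Step 8 (key step).**

What may go wrong: hydrogen migration from the CH2 next to the diazo carbon can compete with the Wolff shift, and the cycloaddition of a fully substituted ketene with an internal alkyne may be slow enough for ketene dimerisation or acylation of the product phenol by the ketene to take over. Secondary photolysis of the phenol at 254 nm is a further drain.

Fallback: the thermal cyclobutenone form of the same benzannulation, which needs neither light nor a carbene-like intermediate; it sets out from 13 and comes back to the route at 18. A (2+2) cycloaddition of 13 with ketene (ethenone, generated separately) should give 2-(3-methylbut-2-enyl)-3-(triisopropylsilyloxy)cyclobut-2-en-1-one F1. Addition of 2-phenylethylmagnesium bromide in the presence of CeCl3 to the carbonyl group of F1 should give racemic 2-(3-methylbut-2-enyl)-1-(2-phenylethyl)-3-(triisopropylsilyloxy)cyclobut-2-en-1-ol F2. Dilute acid then converts F2, with loss of the silanol and transposition of the carbonyl group, into 2-(3-methylbut-2-enyl)-3-(2-phenylethyl)cyclobut-2-en-1-one F3. Heating F3 with a second portion of 13 in toluene at 80–110 °C opens it reversibly to the same vinylketene 14 at low stationary concentration, and the cascade through 15, 16 and 17 comes back to the route at 18.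

**Step 7.**

What may go wrong: deprotonation of ester 10 at its doubly activated α-position (next to the ester and allylic) by the carbenoid or the amide base can compete with carbonyl addition, and the double bond may then move into conjugation. Partial C-silylation of the ynolate is a lesser concern.

Fallback: the ynolate is made by oxidation of an acetylide instead of by ester homologation; it sets out from 10 and comes back to the route at 12. Reduction of 10 with i-Bu2AlH at −78 °C should give 4-methylpent-3-enal F4. Dibromo-olefination of F4 with CBr4 and PPh3 (first stage of the Corey–Fuchs sequence) should give 1,1-dibromo-5-methylhexa-1,4-diene F5. Two equivalents of n-BuLi convert F5 into (5-methylhex-4-en-1-ynyl)lithium F6. F6 is oxidised in the same flask by lithium tert-butyl peroxide (LiOOt-Bu, from t-BuOOH and LiN(SiMe3)2) to the ynolate 12, which is silylated as in step 7 to 13.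

**Step 9.**

What may go wrong: formylation at C1, flanked by the hydroxyl and the phenethyl group, may stall at the hydroxymethyl stage or go on to methoxymethyl by-products on long heating.

Fallback: direct carboxylation of the resorcinol, which replaces steps 9–12; it sets out from 18 and comes back to the route at the target 22. Bu4NF removes the silyl group of 18 to give 2,4-bis(3-methylbut-2-enyl)-5-(2-phenylethyl)benzene-1,3-diol F7. Heating F7 with magnesium methyl carbonate (MeOMgOCO2Me) in DMF should carboxylate the only free ring position, which is ortho to one hydroxyl and para to the other, and give 2,4-dihydroxy-3,5-bis(3-methylbut-2-enyl)-6-(2-phenylethyl)benzoic acid F8. Alkylation of the carboxylate of F8 with MeI and NaHCO3 in DMF comes back to the route at 22.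

**Step 10.**

What may go wrong: the hydrogen-bonded, doubly flanked aldehyde may react slowly, so that hypochlorous acid outruns the scavenger and adds to the prenyl double bonds, and the electron-rich free phenol may be degraded oxidatively by chlorine dioxide.

Fallback: the phenol is masked before the oxidation; it sets out from 19 and comes back to the route at 20. Acetylation of 19 (Ac2O, pyridine, catalytic 4-dimethylaminopyridine) should give 2-acetoxy-3,5-bis(3-methylbut-2-enyl)-6-(2-phenylethyl)-4-(triisopropylsilyloxy)benzaldehyde F9. In F9 the aldehyde is no longer hydrogen-bonded and the ring is less electron-rich. Chlorite oxidation of F9 under the conditions of step 10 should give 2-acetoxy-3,5-bis(3-methylbut-2-enyl)-6-(2-phenylethyl)-4-(triisopropylsilyloxy)benzoic acid F10. K2CO3 in methanol removes the acetate of F10 and comes back to the route at 20.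

## Further compounds

F1 | step 8 | 2-(3-methylbut-2-enyl)-3-(triisopropylsilyloxy)cyclobut-2-en-1-one | O=C1CC(O[Si](C(C)C)(C(C)C)C(C)C)=C1CC=C(C)C
F2 | step 8 | 2-(3-methylbut-2-enyl)-1-(2-phenylethyl)-3-(triisopropylsilyloxy)cyclobut-2-en-1-ol (racemic) | OC1(CCc2ccccc2)CC(O[Si](C(C)C)(C(C)C)C(C)C)=C1CC=C(C)C
F3 | step 8 | 2-(3-methylbut-2-enyl)-3-(2-phenylethyl)cyclobut-2-en-1-one | O=C1CC(CCc2ccccc2)=C1CC=C(C)C
F4 | step 7 | 4-methylpent-3-enal | CC(C)=CCC=O
F5 | step 7 | 1,1-dibromo-5-methylhexa-1,4-diene | CC(C)=CCC=C(Br)Br
F6 | step 7 | (5-methylhex-4-en-1-ynyl)lithium | [Li]C#CCC=C(C)C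
F7 | step 9 | 2,4-bis(3-methylbut-2-enyl)-5-(2-phenylethyl)benzene-1,3-diol | CC(C)=CCc1c(O)cc(CCc2ccccc2)c(CC=C(C)C)c1O
F8 | step 9 | 2,4-dihydroxy-3,5-bis(3-methylbut-2-enyl)-6-(2-phenylethyl)benzoic acid | O=C(O)c1c(O)c(CC=C(C)C)c(O)c(CC=C(C)C)c1CCc1ccccc1
F9 | step 10 | 2-acetoxy-3,5-bis(3-methylbut-2-enyl)-6-(2-phenylethyl)-4-(triisopropylsilyloxy)benzaldehyde | CC(=O)Oc1c(C=O)c(CCc2ccccc2)c(CC=C(C)C)c(O[Si](C(C)C)(C(C)C)C(C)C)c1CC=C(C)C
F10 | step 10 | 2-acetoxy-3,5-bis(3-methylbut-2-enyl)-6-(2-phenylethyl)-4-(triisopropylsilyloxy)benzoic acid | CC(=O)Oc1c(C(=O)O)c(CCc2ccccc2)c(CC=C(C)C)c(O[Si](C(C)C)(C(C)C)C(C)C)c1CC=C(C)C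
A1 | alternative 1 | methyl 2,4-bis(methoxymethoxy)-3,5-bis(3-methylbut-2-enyl)-6-(2-phenylethyl)benzoate | COC(=O)c1c(OCOC)c(CC=C(C)C)c(OCOC)c(CC=C(C)C)c1CCc1ccccc1
A2 | alternative 1 | 1-chloro-3,5-bis(methoxymethoxy)-2,4-bis(3-methylbut-2-enyl)benzene | Clc1cc(OCOC)c(CC=C(C)C)c(OCOC)c1CC=C(C)C
A3 | alternative 2 | 7-hydroxy-2,2-dimethyl-6,8-bis(3-methylbut-2-enyl)-5-(2-phenylethyl)-4H-1,3-benzodioxin-4-one | CC1(C)OC(=O)c2c(CCc3ccccc3)c(CC=C(C)C)c(O)c(CC=C(C)C)c2O1
A4 | alternative 2 | 6-[1,3-bis(3-methylbut-2-enyl)-2,4-dioxo-6-phenylhexyl]-2,2-dimethyl-4H-1,3-dioxin-4-one (mixture of stereoisomers and tautomers) | CC1(C)OC(=CC(=O)O1)C(CC=C(C)C)C(=O)C(CC=C(C)C)C(=O)CCc1ccccc1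
A5 | alternative 3 | methyl 2-acetoxy-4-hydroxy-3,5-bis(3-methylbut-2-enyl)-6-(2-phenylethyl)benzoate | COC(=O)c1c(OC(C)=O)c(CC=C(C)C)c(O)c(CC=C(C)C)c1CCc1ccccc1
A6 | alternative 3 | methyl 4-acetoxy-3-(3-methylbut-2-enyl)-2-oxo-6-(2-phenylethyl)-2H-pyran-5-carboxylate | COC(=O)C1=C(CCc2ccccc2)OC(=O)C(CC=C(C)C)=C1OC(C)=O
A7 | alternative 3 | 1,1-bis(trimethylsilyloxy)-5-methylhexa-1,4-diene | CC(C)=CCC=C(O[Si](C)(C)C)O[Si](C)(C)C
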